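**Retrosynthetic overview**
1. Last C–C bond: the ketol C8–aryl bond, made by Ni-catalysed stereoconvergent (radical) arylation of racemic bromoketone 29 with the arylzinc of lactone 24; then global desilylation.
2. Key disconnection: the lactone C3–C4 (8–8′) bond, made by Fe(III)-mediated oxidative radical heterocoupling of two enolates, imide 18 (ring B) and the phenylcoumaran ester 13.
3. Phenylcoumaran: auxiliary-controlled phenoxyl-radical 8–5′ cross-coupling of feruloyl sultam 9 with dihydroferulate 6.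
4. All four guaiacyl rings come from catechol via 4-iodoguaiacol 3 plus acrylic C3 units (Heck); the ketol C3 unit comes from β-propiolactone.
5. Ring order: dihydrobenzofuran first (step 6), γ-butyrolactone second (step 13).

Assumption: the (4S)-oxazolidinone and the chosen pybox antipode are taken to induce the configurations drawn; if a sense is opposite, the mirror-image auxiliary or ligand is used with no other change. The sultam enantiomer that gives the (2S,3S)-coumaran (11, or F1 in the fallback) is chosen by trial.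

Abbreviations: TBS = tert-butyldimethylsilyl; Cou = (2S,3R)-2-[4-(TBSO)-3-methoxyphenyl]-3-(TBSOCH2)-7-methoxy-2,3-dihydro-1-benzofuran-5-yl; ArB = 4-(TBSO)-3-iodo-5-methoxyphenyl.

**Route**

Step 1
Reactants: 1 catechol
Product: 2 guaiacol (2-methoxyphenol)
Conditions: MeI (0.9 eq), K2CO3 (1.0 eq), acetone, reflux; extraction/distillation
Reagents that add atoms: iodomethane (CI)
Why: Williamson mono-O-methylation, with sub-stoichiometric MeI limiting veratrole formation and unreacted catechol recycled.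

Step 2
Reactants: 2 guaiacol
Product: 3 4-iodo-2-methoxyphenol
Conditions: NIS (1.0 eq), TsOH·H2O (10 mol %), MeCN, 0 °C → rt
Reagents that add atoms: N-iodosuccinimide (O=C1CCC(=O)N1I)
Why: electrophilic aromatic iodination para to the free OH, the stronger donor.

Step 3
Reactants: 3 4-iodo-2-methoxyphenol; 4 isopropyl acrylate
Product: 6 isopropyl 3-(4-hydroxy-3-methoxyphenyl)propanoate, via isopropyl ferulate 5 (not isolated)
Conditions: Pd/C (5 mol %), NaOAc (1.5 eq), DMF, 100 °C; then H2 (5 bar), rt, same vessel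
Reagents that add atoms: none
Why: Mizoroki–Heck arylation followed by hydrogenation of the cinnamate C=C on the same heterogeneous Pd.

Step 4
Reactants: 7 acryloyl chloride
Product: 8 N-acryloylbornane-10,2-sultam
Conditions: enantiopure bornane-10,2-sultam, NaH, toluene, 0 °C; then 7, CuCl (cat.), rt
Reagents that add atoms: bornane-10,2-sultam (CC1(C)C2CCC13CS(=O)(=O)NC3C2)
Why: N-acylation of the sultam sodium salt (Oppolzer acylation).

Step 5
Reactants: 3 4-iodo-2-methoxyphenol; 8 N-acryloyl sultam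
Product: 9 N-[(E)-feruloyl]bornane-10,2-sultam
Conditions: Pd(OAc)2 (3 mol %), NaHCO3 (2.5 eq), Bu4NCl (1 eq), DMF, 60 °C
Reagents that add atoms: none
Why: ligand-free (Jeffery) Heck reaction giving the E-alkene under conditions mild enough for the free phenol and the acyl sultam.

Step 6
Reactants: 9 feruloyl sultam; 6 isopropyl dihydroferulate (4 eq, excess recovered)
Product: 11 isopropyl 3-[(2S,3S)-2-(4-hydroxy-3-methoxyphenyl)-7-methoxy-3-[(bornane-10,2-sultam-N-yl)carbonyl]-2,3-dihydro-1-benzofuran-5-yl]propanoate, via quinone methide 10 (not isolated)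
Conditions: Ag2O (1.5 eq), CH2Cl2/acetone, rt, dark; 9 added over 10 h
Reagents that add atoms: none
Why: Proposed new method: Ag2O oxidises both phenols to phenoxyl radicals, and slow addition keeps the feruloyl radical (spin at C8) dilute so that it is trapped at C8 by the excess non-conjugated guaiacyl radical of 6 at its free C5 (8–5′ cross-coupling) rather than by itself; the sultam shields one C8 face (sets C3), ring C re-aromatises and its phenol closes onto quinone methide 10 anti to the acyl group (sets C2, trans); the closest known reactions are the auxiliary-controlled Ag2O homo-dimerisation of feruloyl sultams to dehydrodiferulates and the oxidative cross-coupling of monolignols with saturated guaiacyl phenols.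

Step 7
Reactants: 11 coumaran acyl sultam
Product: 12 isopropyl 3-[(2S,3R)-2-(4-hydroxy-3-methoxyphenyl)-3-(hydroxymethyl)-7-methoxy-2,3-dihydro-1-benzofuran-5-yl]propanoate
Conditions: LiBH4 (2 eq), H2O (2 eq), Et2O/THF, 0 °C
Reagents that add atoms: none
Why: reductive cleavage of the activated N-acyl sultam to the primary alcohol while the hindered isopropyl ester survives; geometry is unchanged and the C3 label changes S→R only through CIP priority.

Step 8
Reactants: 12 coumaran diol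
Product: 13 isopropyl 3-(Cou)propanoate
Conditions: TBSOTf (2.5 eq), 2,6-lutidine (3 eq), CH2Cl2, 0 °C
Reagents that add atoms: TBSOTf (CC(C)(C)[Si](C)(C)OS(=O)(=O)C(F)(F)F)
Why: silylation of phenol and primary alcohol so that no acidic or oxidisable OH remains for the enolate coupling.

Step 9
Reactants: 7 acryloyl chloride
Product: 14 (4S)-3-acryloyl-4-benzyl-1,3-oxazolidin-2-one
Conditions: (4S)-4-benzyl-1,3-oxazolidin-2-one, LiCl, Et3N, THF, −20 °C → rt
Reagents that add atoms: (4S)-4-benzyl-1,3-oxazolidin-2-one (O=C1N[C@@H](Cc2ccccc2)CO1)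
Why: LiCl/Et3N-mediated N-acylation of the Evans auxiliary, which avoids anionic polymerisation of the acrylate.

Step 10
Reactants: 3 4-iodo-2-methoxyphenol; 14 N-acryloyl oxazolidinone
Product: 16 (4S)-4-benzyl-3-[3-(4-hydroxy-3-methoxyphenyl)propanoyl]-1,3-oxazolidin-2-one, via N-feruloyl oxazolidinone 15 (not isolated)
Conditions: Pd/C (5 mol %), NaOAc (1.5 eq), DMF, 90 °C; then H2 (5 bar), rt, same vessel
Reagents that add atoms: none
Why: Heck arylation then hydrogenation of the enoyl C=C on the same Pd, as in step 3.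

Step 11
Reactants: 16 dihydroferuloyl imide
Product: 18 (4S)-4-benzyl-3-[3-(ArB)propanoyl]-1,3-oxazolidin-2-one, via iodophenol 17 (not isolated)
Conditions: NIS (1.05 eq), TsOH·H2O (10 mol %), CH2Cl2/MeCN, 0 °C → rt; then 2,6-lutidine (3 eq), TBSOTf (1.5 eq), 0 °C
Reagents that add atoms: N-iodosuccinimide (O=C1CCC(=O)N1I); TBSOTf (CC(C)(C)[Si](C)(C)OS(=O)(=O)C(F)(F)F)
Why: electrophilic iodination at the only free position ortho to OH (para is blocked), then in situ silylation of the hindered phenol.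

Step 12 (key step)
Reactants: 18 imide (1.0 eq); 13 ester (1.0 eq)
Product: 21 isopropyl (2RS,3R)-4-[(4S)-4-benzyl-2-oxo-1,3-oxazolidin-3-yl]-3-(ArB-methyl)-2-(Cou-methyl)-4-oxobutanoate, via lithium imide enolate 19 (not isolated), via lithium ester enolate 20 (not isolated)
Conditions: LDA (2.1 eq), THF, −78 °C, 30 min; Fe(acac)3 (2.2 eq), −78 °C → rt
Reagents that add atoms: none
Why: oxidative enolate heterocoupling in which Fe(III) oxidises the mixed enolate aggregate by single-electron transfer to an α-carbonyl radical that couples with the second enolate, the new bond forming anti to the auxiliary benzyl group on the chelated Z-imide enolate (sets C3 as R) while the ester α-centre forms as an epimer mixture that is corrected in step 13.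

Step 13
Reactants: 21 succinate
Product: 24 (3R,4R)-4-(ArB-methyl)-3-(Cou-methyl)oxolan-2-one, via hydroxy ester 22 (not isolated), via cis-lactone 23 (not isolated)
Conditions: LiBH4 (1.5 eq), H2O (1.5 eq), THF/Et2O, 0 °C; then DBU (1 eq), toluene, 60 °C
Reagents that add atoms: none
Why: chemoselective reduction of the imide carbonyl releases the auxiliary, the γ-hydroxy isopropyl ester lactonises, and DBU epimerises the lactone α-centre to the thermodynamically favoured trans-3,4-dibenzyl lactone (sets C3 as R).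

Step 14
Reactants: 3 4-iodo-2-methoxyphenol; 25 β-propiolactone
Product: 27 3-hydroxy-1-(4-hydroxy-3-methoxyphenyl)propan-1-one, via dilithio phenolate 26 (not isolated)
Conditions: t-BuLi (3.1 eq), THF, −78 °C; then added to 25 (1.1 eq), THF, −78 °C; 1 M HCl
Reagents that add atoms: none
Why: O-deprotonation and iodine–lithium exchange, then acyl attack of the aryllithium on the strained lactone with ring opening, the resulting para-oxido aryl ketone being a vinylogous carboxylate that resists a second addition.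

Step 15
Reactants: 27 hydroxy ketone
Product: 29 (±)-2-bromo-3-(TBSO)-1-[4-(TBSO)-3-methoxyphenyl]propan-1-one, via tris-TBS enol silane 28 (not isolated)
Conditions: TBSOTf (3.3 eq), Et3N (4 eq), CH2Cl2, 0 °C → rt; then NBS (1.05 eq), THF, −78 → 0 °C
Reagents that add atoms: TBSOTf (CC(C)(C)[Si](C)(C)OS(=O)(=O)C(F)(F)F); N-bromosuccinimide (O=C1CCC(=O)N1Br)
Why: one-pot silylation of phenol, alcohol and ketone (soft enolisation) followed by electrophilic bromination of the enol silane, the most nucleophilic site.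

Step 16
Reactants: 24 iodo lactone; 29 bromoketone (1.5 eq)
Product: 31 (3R,4R)-4-({4-(TBSO)-3-[(2S)-3-(TBSO)-1-[4-(TBSO)-3-methoxyphenyl]-1-oxopropan-2-yl]-5-methoxyphenyl}methyl)-3-(Cou-methyl)oxolan-2-one, via arylzinc iodide 30 (not isolated)
Conditions: Zn dust (3 eq), LiCl (1.5 eq), THF, 50 °C; then 29, NiCl2·glyme (10 mol %), chiral pybox (13 mol %), glyme/THF, −30 °C
Reagents that add atoms: none
Why: Knochel zinc insertion (lactone-tolerant) then Ni-catalysed stereoconvergent Negishi α-arylation, in which Ni(I) abstracts Br to give a planar α-keto radical that is captured by the chiral (pybox)Ni–aryl, so both enantiomers of 29 converge on 8S under ligand control at a temperature where the labile α-aryl ketone does not epimerise.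

Step 17
Reactants: 31 penta-TBS ether
Product: 32 target CNP0111438.1
Conditions: TBAF (7 eq), AcOH (7 eq), THF, 0 °C → rt
Reagents that add atoms: none
Why: buffered fluoride desilylation of three aryl and two primary TBS ethers under near-neutral conditions that avoid epimerisation, retro-aldol and benzofuran formation at the ketol.

**Compound list**

1 | catechol | Oc1ccccc1O | starting material
2 | guaiacol | COc1ccccc1O | intermediate
3 | 4-iodo-2-methoxyphenol | COc1cc(I)ccc1O | intermediate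
4 | isopropyl acrylate | C=CC(=O)OC(C)C | starting material
5 | isopropyl (E)-ferulate | COc1cc(/C=C/C(=O)OC(C)C)ccc1O | intermediate
6 | isopropyl 3-(4-hydroxy-3-methoxyphenyl)propanoate | COc1cc(CCC(=O)OC(C)C)ccc1O | intermediate
7 | acryloyl chloride | C=CC(Cl)=O | starting material
8 | N-acryloylbornane-10,2-sultam (one enantiomer; configuration of the sultam not encoded in any of the SMILES) | C=CC(=O)N1C2CC3CCC2(CS1(=O)=O)C3(C)C | intermediate
9 | N-[(E)-feruloyl]bornane-10,2-sultam | COc1cc(/C=C/C(=O)N2C3CC4CCC3(CS2(=O)=O)C4(C)C)ccc1O | intermediate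
10 | 8–5′-coupled p-quinone methide (ring C phenol, ring D methoxy-quinone methide, C8 configured as in 11) | CC(C)OC(=O)CCc1cc(OC)c(O)c(c1)[C@H](C(=O)N2C3CC4CCC3(CS2(=O)=O)C4(C)C)C=C1C=CC(=O)C(OC)=C1 | intermediate
11 | isopropyl 3-[(2S,3S)-2-(4-hydroxy-3-methoxyphenyl)-7-methoxy-3-(sultam-N-carbonyl)-2,3-dihydro-1-benzofuran-5-yl]propanoate | CC(C)OC(=O)CCc1cc(OC)c2c(c1)[C@H](C(=O)N3C4CC5CCC4(CS3(=O)=O)C5(C)C)[C@@H](c1ccc(O)c(OC)c1)O2 | intermediate
12 | isopropyl 3-[(2S,3R)-2-(4-hydroxy-3-methoxyphenyl)-3-(hydroxymethyl)-7-methoxy-2,3-dihydro-1-benzofuran-5-yl]propanoate | CC(C)OC(=O)CCc1cc(OC)c2c(c1)[C@H](CO)[C@@H](c1ccc(O)c(OC)c1)O2 | intermediate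
13 | isopropyl 3-(Cou)propanoate (bis-TBS ether of 12) | CC(C)OC(=O)CCc1cc(OC)c2c(c1)[C@H](CO[Si](C)(C)C(C)(C)C)[C@@H](c1ccc(O[Si](C)(C)C(C)(C)C)c(OC)c1)O2 | intermediate
14 | (4S)-3-acryloyl-4-benzyl-1,3-oxazolidin-2-one | C=CC(=O)N1[C@@H](Cc2ccccc2)COC1=O | intermediate
15 | (4S)-4-benzyl-3-[(E)-feruloyl]-1,3-oxazolidin-2-one | COc1cc(/C=C/C(=O)N2[C@@H](Cc3ccccc3)COC2=O)ccc1O | intermediate
16 | (4S)-4-benzyl-3-[3-(4-hydroxy-3-methoxyphenyl)propanoyl]-1,3-oxazolidin-2-one | COc1cc(CCC(=O)N2[C@@H](Cc3ccccc3)COC2=O)ccc1O | intermediate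
17 | (4S)-4-benzyl-3-[3-(4-hydroxy-3-iodo-5-methoxyphenyl)propanoyl]-1,3-oxazolidin-2-one | COc1cc(CCC(=O)N2[C@@H](Cc3ccccc3)COC2=O)cc(I)c1O | intermediate
18 | (4S)-4-benzyl-3-[3-(ArB)propanoyl]-1,3-oxazolidin-2-one | COc1cc(CCC(=O)N2[C@@H](Cc3ccccc3)COC2=O)cc(I)c1O[Si](C)(C)C(C)(C)C | intermediate
19 | lithium (Z)-enolate of 18 | COc1cc(C/C=C(\O[Li])N2[C@@H](Cc3ccccc3)COC2=O)cc(I)c1O[Si](C)(C)C(C)(C)C | intermediate
20 | lithium enolate of 13 | CC(C)OC(O[Li])=CCc1cc(OC)c2c(c1)[C@H](CO[Si](C)(C)C(C)(C)C)[C@@H](c1ccc(O[Si](C)(C)C(C)(C)C)c(OC)c1)O2 | intermediate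
21 | isopropyl (2RS,3R)-4-[(4S)-4-benzyl-2-oxo-1,3-oxazolidin-3-yl]-3-(ArB-methyl)-2-(Cou-methyl)-4-oxobutanoate (C2 epimer mixture) | COc1cc(C[C@@H](C(=O)N2[C@@H](Cc3ccccc3)COC2=O)C(C(=O)OC(C)C)Cc2cc(OC)c3c(c2)[C@H](CO[Si](C)(C)C(C)(C)C)[C@@H](c2ccc(O[Si](C)(C)C(C)(C)C)c(OC)c2)O3)cc(I)c1O[Si](C)(C)C(C)(C)C | intermediate
22 | isopropyl (2RS,3R)-4-hydroxy-3-(ArB-methyl)-2-(Cou-methyl)butanoate | COc1cc(C[C@@H](CO)C(C(=O)OC(C)C)Cc2cc(OC)c3c(c2)[C@H](CO[Si](C)(C)C(C)(C)C)[C@@H](c2ccc(O[Si](C)(C)C(C)(C)C)c(OC)c2)O3)cc(I)c1O[Si](C)(C)C(C)(C)C | intermediate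
23 | (3S,4R)-4-(ArB-methyl)-3-(Cou-methyl)oxolan-2-one (cis) | COc1cc(C[C@H]2COC(=O)[C@H]2Cc2cc(OC)c3c(c2)[C@H](CO[Si](C)(C)C(C)(C)C)[C@@H](c2ccc(O[Si](C)(C)C(C)(C)C)c(OC)c2)O3)cc(I)c1O[Si](C)(C)C(C)(C)C | intermediate
24 | (3R,4R)-4-(ArB-methyl)-3-(Cou-methyl)oxolan-2-one (trans) | COc1cc(C[C@H]2COC(=O)[C@@H]2Cc2cc(OC)c3c(c2)[C@H](CO[Si](C)(C)C(C)(C)C)[C@@H](c2ccc(O[Si](C)(C)C(C)(C)C)c(OC)c2)O3)cc(I)c1O[Si](C)(C)C(C)(C)C | intermediate
25 | β-propiolactone (oxetan-2-one) | O=C1CCO1 | starting material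
26 | lithium 4-lithio-2-methoxyphenolate | [Li]Oc1ccc([Li])cc1OC | intermediate
27 | 3-hydroxy-1-(4-hydroxy-3-methoxyphenyl)propan-1-one | COc1cc(C(=O)CCO)ccc1O | intermediate
28 | (Z)-1,3-bis(TBSO)-1-[4-(TBSO)-3-methoxyphenyl]prop-1-ene | COc1cc(/C(O[Si](C)(C)C(C)(C)C)=C/CO[Si](C)(C)C(C)(C)C)ccc1O[Si](C)(C)C(C)(C)C | intermediate
29 | (±)-2-bromo-3-(TBSO)-1-[4-(TBSO)-3-methoxyphenyl]propan-1-one | COc1cc(C(=O)C(Br)CO[Si](C)(C)C(C)(C)C)ccc1O[Si](C)(C)C(C)(C)C | intermediate
30 | arylzinc iodide of 24 (ZnI in place of I) | COc1cc(C[C@H]2COC(=O)[C@@H]2Cc2cc(OC)c3c(c2)[C@H](CO[Si](C)(C)C(C)(C)C)[C@@H](c2ccc(O[Si](C)(C)C(C)(C)C)c(OC)c2)O3)cc([Zn]I)c1O[Si](C)(C)C(C)(C)C | intermediate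
31 | penta-TBS ether of the target (8S; lactone 3R,4R; coumaran 2S,3R) | COc1cc(C(=O)[C@H](CO[Si](C)(C)C(C)(C)C)c2cc(C[C@H]3COC(=O)[C@@H]3Cc3cc(OC)c4c(c3)[C@H](CO[Si](C)(C)C(C)(C)C)[C@@H](c3ccc(O[Si](C)(C)C(C)(C)C)c(OC)c3)O4)cc(OC)c2O[Si](C)(C)C(C)(C)C)ccc1O[Si](C)(C)C(C)(C)C | intermediate
32 | (3R,4R)-4-({4-hydroxy-3-[(2S)-3-hydroxy-1-(4-hydroxy-3-methoxyphenyl)-1-oxopropan-2-yl]-5-methoxyphenyl}methyl)-3-{[(2S,3R)-2-(4-hydroxy-3-methoxyphenyl)-3-(hydroxymethyl)-7-methoxy-2,3-dihydro-1-benzofuran-5-yl]methyl}oxolan-2-one | COc1cc(C(=O)[C@H](CO)c2cc(C[C@H]3COC(=O)[C@@H]3Cc3cc(OC)c4c(c3)[C@H](CO)[C@@H](c3ccc(O)c(OC)c3)O4)cc(OC)c2O)ccc1O | target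

**Totals**

Total step count: 17.
Longest linear sequence: 10 steps (1 → 2 → 5 → 6 → 7 → 8 → 12 → 13 → 16 → 17).

**Three steps most likely to fail**

Step 6 (cross-coupling may lose to homo-dimerisation of 9 or to β–O–4 coupling, and the auxiliary control is only precedented for homo-coupling). The fallback sets out from 9 and returns at 11. Feruloyl sultam 9 is dimerised alone with Ag2O, the precedented auxiliary-controlled case, to the (2S,3S)-bis-sultam dehydrodimer F1. Hydrogenation (H2, Pd/C, EtOAc) saturates the cinnamoyl C=C to give the dihydro bis-sultam F2. Ti(OiPr)4 in i-PrOH at 80 °C then transesterifies only the unhindered 3-arylpropanoyl sultam, the α-branched benzylic C3 acyl sultam being shielded, and delivers 11.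

Step 12 (statistical homo-coupling of either enolate and modest facial control in a coupling of two large fragments). The fallback sets out from 18 and 13 and returns at 21, keeping the bond radical-formed but making the coupling stepwise. Imide 18 is brominated (NaHMDS, then NBS, −78 °C) to the α-bromo imide F3. Ester 13 is converted (LDA, TMSCl, −78 °C) to the trimethylsilyl ketene acetal F4. With fac-Ir(ppy)3 (1 mol %), MgBr2·OEt2, 2,6-lutidine and blue LEDs at −20 °C, the chelated α-imidyl radical from F3 adds to F4 anti to the auxiliary benzyl group. Oxidation and desilylation of the adduct radical give 21 with no homo-dimer channel.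

Step 16 (β-silyloxide elimination from the α-keto radical or Ni enolate, slow zinc insertion, and an ortho-silyloxy arylzinc outside the usual scope). The fallback sets out from 3 (via 26) and 24 (via 30) and returns at 32; it avoids any β-leaving group and sets C8 by an aldol instead. Dilithio species 26 is acylated with N-methoxy-N-methylacetamide (CC(=O)N(C)OC) to give acetovanillone F5. TBSOTf/Et3N gives the bis-TBS enol silane F6, and NBS converts it to the primary bromoketone F7. An achiral Ni- or Pd-catalysed Negishi coupling of F7 with arylzinc 30 gives the deoxybenzoin F8. Soft enolisation (TMSOTf, Et3N; the doubly benzylic ketone is far more acidic than the lactone) gives the Z-trimethylsilyl enol ether F9. Catalytic asymmetric hydroxymethylation of F9 (aqueous HCHO, Sc(OTf)3/chiral bipyridine, DME/H2O, −20 °C, Mukaiyama aldol) installs CH2OH and sets 8S, giving the tetra-TBS ketol F10. F10 is desilylated under the step 17 conditions to give 32.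

**Further compounds**

F1 | step 6 | (2S,3S)-bis-sultam dehydrodimer of 9 (coumaran with C3 acyl sultam and C5 (E)-acryloyl sultam) | O=C(/C=C/c1cc(OC)c2c(c1)[C@H](C(=O)N3C4CC5CCC4(CS3(=O)=O)C5(C)C)[C@@H](c1ccc(O)c(OC)c1)O2)N1C2CC3CCC2(CS1(=O)=O)C3(C)C
F2 | step 6 | dihydro bis-sultam (C5 3-propanoyl sultam) | O=C(CCc1cc(OC)c2c(c1)[C@H](C(=O)N3C4CC5CCC4(CS3(=O)=O)C5(C)C)[C@@H](c1ccc(O)c(OC)c1)O2)N1C2CC3CCC2(CS1(=O)=O)C3(C)C
F3 | step 12 | (4S)-4-benzyl-3-[2-bromo-3-(ArB)propanoyl]-1,3-oxazolidin-2-one (either C2 epimer) | COc1cc(CC(Br)C(=O)N2[C@@H](Cc3ccccc3)COC2=O)cc(I)c1O[Si](C)(C)C(C)(C)C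
F4 | step 12 | isopropyl trimethylsilyl ketene acetal of 13 | CC(C)OC(O[Si](C)(C)C)=CCc1cc(OC)c2c(c1)[C@H](CO[Si](C)(C)C(C)(C)C)[C@@H](c1ccc(O[Si](C)(C)C(C)(C)C)c(OC)c1)O2
F5 | step 16 | acetovanillone (1-(4-hydroxy-3-methoxyphenyl)ethan-1-one) | CC(=O)c1ccc(O)c(OC)c1
F6 | step 16 | 1-(TBSO)-1-[4-(TBSO)-3-methoxyphenyl]ethene | C=C(O[Si](C)(C)C(C)(C)C)c1ccc(O[Si](C)(C)C(C)(C)C)c(OC)c1
F7 | step 16 | 2-bromo-1-[4-(TBSO)-3-methoxyphenyl]ethan-1-one | COc1cc(C(=O)CBr)ccc1O[Si](C)(C)C(C)(C)C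
F8 | step 16 | tetra-TBS deoxybenzoin (31 without the CH2OTBS group) | COc1cc(C(=O)Cc2cc(C[C@H]3COC(=O)[C@@H]3Cc3cc(OC)c4c(c3)[C@H](CO[Si](C)(C)C(C)(C)C)[C@@H](c3ccc(O[Si](C)(C)C(C)(C)C)c(OC)c3)O4)cc(OC)c2O[Si](C)(C)C(C)(C)C)ccc1O[Si](C)(C)C(C)(C)C
F9 | step 16 | (Z)-trimethylsilyl enol ether of F8 | COc1cc(/C(O[Si](C)(C)C)=C/c2cc(C[C@H]3COC(=O)[C@@H]3Cc3cc(OC)c4c(c3)[C@H](CO[Si](C)(C)C(C)(C)C)[C@@H](c3ccc(O[Si](C)(C)C(C)(C)C)c(OC)c3)O4)cc(OC)c2O[Si](C)(C)C(C)(C)C)ccc1O[Si](C)(C)C(C)(C)C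
F10 | step 16 | tetra-TBS ketol (31 with free ketol CH2OH; 8S) | COc1cc(C(=O)[C@H](CO)c2cc(C[C@H]3COC(=O)[C@@H]3Cc3cc(OC)c4c(c3)[C@H](CO[Si](C)(C)C(C)(C)C)[C@@H](c3ccc(O[Si](C)(C)C(C)(C)C)c(OC)c3)O4)cc(OC)c2O[Si](C)(C)C(C)(C)C)ccc1O[Si](C)(C)C(C)(C)C
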